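**Plan**

1. Retrosynthesis: the C7 methoxymethyl ether is cut last. Ring C is then opened at C3–C4 (retro-hydroacylation) to the aldehyde/enol ether 17. Next the vinylic bromine helper, the O1–C2 bond (phenol 7 + bromoalkyne 15), the ring A prenyl bond (Claisen), and in ring B the aryl–alkyne bond, the chromane C–O bond and the two ortho-prenyl bonds are cut.
2. Enabling feature: ring C is a β-aryloxy ketone whose carbonyl carbon C4 sits on ring A ortho to O1 and whose C2 carries only H, O1 and ring B. The ring is therefore the isomer of a formyl C4–H bond added across a 1,1-disubstituted enol ether C2=C3; O1 can chelate rhodium and the full substitution of C2 forces 6-endo closure.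
3. Forward: ring A aldehyde 7 (steps 1–4) and bromoalkyne 15 (steps 5–8, ring B chromane closed in step 6) are joined at O1–C2 (step 9). Bromine is removed (step 10), ring C is closed at C3–C4 (step 11) and the phenol is freed (step 12).
4. Stereochemistry: the single stereocentre C2 (S) is created in step 11 by the chiral rhodium–bisphosphine catalyst (hydride to the Re face of C2) and is kept because the last step is acidic and mild.

Key step: step 11

Remark: prenyl = 3-methylbut-2-en-1-yl and chroman = 3,4-dihydro-2H-chromene throughout. The sense of induction of the new catalytic step cannot be fixed on paper; the ligand enantiomer that delivers hydride to the Re face of C2 in step 11 is chosen by trial on a model substrate.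

**Route**

Step 1
Reactants: 1 2,4-dihydroxybenzaldehyde; 2 3-chloro-3-methylbut-1-yne
Product: 3 2-hydroxy-4-[(2-methylbut-3-yn-2-yl)oxy]benzaldehyde
Conditions: K2CO3, KI, CuI (cat.), acetone, reflux
Reagents that add atoms: none
Why: Copper-catalysed O-alkylation of the phenoxide with the tertiary propargylic chloride should take the 4-OH only, because the 2-OH is tied up in a hydrogen bond to the formyl group.

Step 2
Reactants: 3 2-hydroxy-4-[(2-methylbut-3-yn-2-yl)oxy]benzaldehyde
Product: 4 2-hydroxy-4-[(2-methylbut-3-en-2-yl)oxy]benzaldehyde
Conditions: H2 (1 atm), Pd/CaCO3 poisoned with Pb(OAc)2, quinoline, EtOAc, rt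
Reagents that add atoms: none
Why: Semihydrogenation of the terminal alkyne over poisoned palladium should stop at the alkene and leave the aryl aldehyde untouched.

Step 3
Reactants: 4 2-hydroxy-4-[(2-methylbut-3-en-2-yl)oxy]benzaldehyde
Product: 6 2,4-dihydroxy-3-prenylbenzaldehyde, via Claisen dienone 5 (not isolated)
Conditions: PhNEt2, 130 °C
Reagents that add atoms: none
Why: Aromatic Claisen rearrangement of the 1,1-dimethylallyl ether should go to the ortho position between the two oxygens, because the chelated 2-hydroxybenzaldehyde unit gives that ring bond the higher double-bond character, and tautomerisation of dienone 5 restores the arene with a normal prenyl group.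

Step 4
Reactants: 6 2,4-dihydroxy-3-prenylbenzaldehyde
Product: 7 2-hydroxy-4-(methoxymethoxy)-3-prenylbenzaldehyde
Conditions: MOMCl, K2CO3, acetone, 0 °C to rt
Reagents that add atoms: chloromethyl methyl ether (MOMCl), COCCl
Why: Williamson-type alkylation with the chloromethyl ether should take the 4-OH only, since the 2-OH is chelated to the aldehyde and is the weaker nucleophile.

Step 5
Reactants: 8 4-iodophenol; 9 prenyl bromide (1-bromo-3-methylbut-2-ene, 2.2 equiv)
Product: 11 4-iodo-2,6-diprenylphenol, via 4-iodo-2-prenylphenol 10 (not isolated)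
Conditions: NaH, toluene, 0 °C to rt
Reagents that add atoms: none
Why: Ortho-selective C-alkylation of the sodium phenoxide as a tight ion pair in a non-polar solvent should put one prenyl group on each free ortho position, the para position being blocked by iodine.

Step 6
Reactants: 11 4-iodo-2,6-diprenylphenol
Product: 12 6-iodo-2,2-dimethyl-8-prenylchromane
Conditions: Amberlyst 15 (sulfonic acid resin), toluene, 60 °C
Reagents that add atoms: none
Why: Acid-catalysed intramolecular hydroalkoxylation (tertiary cation trapped by the phenol in a six-membered ring) can consume only one of the two prenyl groups because there is only one hydroxyl, so the second stays as the C8 prenyl group.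

Step 7
Reactants: 12 6-iodo-2,2-dimethyl-8-prenylchromane; 13 ethynyltrimethylsilane
Product: 14 [(2,2-dimethyl-8-prenylchroman-6-yl)ethynyl]trimethylsilane
Conditions: PdCl2(PPh3)2 (cat.), CuI (cat.), Et3N, THF, rt
Reagents that add atoms: none
Why: Sonogashira coupling of the aryl iodide with the silyl-capped alkyne installs the two carbons that become C2 and C3 of ring C.

Step 8
Reactants: 14 [(2,2-dimethyl-8-prenylchroman-6-yl)ethynyl]trimethylsilane
Product: 15 6-(bromoethynyl)-2,2-dimethyl-8-prenylchromane
Conditions: NBS, AgNO3 (cat.), acetone, rt, dark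
Reagents that add atoms: N-bromosuccinimide (NBS), O=C1CCC(=O)N1Br
Why: Silver-catalysed desilylative bromination of the alkynylsilane should give the 1-bromoalkyne, the acetylide pathway being faster than attack of the bromine source on the trisubstituted double bond.

Step 9
Reactants: 7 2-hydroxy-4-(methoxymethoxy)-3-prenylbenzaldehyde; 15 6-(bromoethynyl)-2,2-dimethyl-8-prenylchromane
Product: 16 2-{[(Z)-2-bromo-1-(2,2-dimethyl-8-prenylchroman-6-yl)ethenyl]oxy}-4-(methoxymethoxy)-3-prenylbenzaldehyde
Conditions: Cs2CO3, DMF, 100 °C
Reagents that add atoms: none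
Why: Base-mediated anti-hydroalkoxylation of a 1-bromoalkyne should put the phenoxide oxygen on the aryl-bearing alkyne carbon, because the developing vinyl anion is stabilised on the bromine-bearing carbon, and protonation gives the (Z)-2-bromovinyl aryl ether with the O1–C2 bond in place and no stereocentre.

Step 10
Reactants: 16 2-{[(Z)-2-bromo-1-(2,2-dimethyl-8-prenylchroman-6-yl)ethenyl]oxy}-4-(methoxymethoxy)-3-prenylbenzaldehyde
Product: 17 2-{[1-(2,2-dimethyl-8-prenylchroman-6-yl)ethenyl]oxy}-4-(methoxymethoxy)-3-prenylbenzaldehyde
Conditions: Pd(PPh3)4 (cat.), Bu3SnH, THF, rt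
Reagents that add atoms: none
Why: Palladium-catalysed hydrodehalogenation (oxidative addition of zerovalent palladium to the vinyl C–Br bond, hydride transfer from tin, reductive elimination) should remove the bromine that only steered the regiochemistry of step 9 and spare the aldehyde, the enol ether and the prenyl groups.

Step 11
Reactants: 17 2-{[1-(2,2-dimethyl-8-prenylchroman-6-yl)ethenyl]oxy}-4-(methoxymethoxy)-3-prenylbenzaldehyde
Product: 18 (2S)-2-(2,2-dimethyl-8-prenylchroman-6-yl)-7-(methoxymethoxy)-8-prenylchroman-4-one
Conditions: [Rh(cod)Cl]2 (2.5 mol%), DTBM-SEGPHOS (5.5 mol%, the enantiomer that delivers 18), NaB[3,5-(CF3)2C6H3]4 (6 mol%), THF, 60 °C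
Reagents that add atoms: none
Why: Proposed new method: oxidative addition of the formyl C–H bond to the cationic monovalent rhodium–bisphosphine complex, helped by coordination of the neighbouring ether oxygen O1 and of the enol ether, should give an acyl hydride of trivalent rhodium; reversible hydride insertion then places H on C2 and rhodium on the terminal carbon C3, and C–C reductive elimination from the seven-membered acyl–alkyl rhodacycle forms the C3–C4 bond and returns the catalyst. The closest known reaction type is the rhodium/chiral bisphosphine-catalysed endo- and enantioselective hydroacylation of ortho-allylbenzaldehydes bearing a 1,1-disubstituted alkene (to 3-substituted tetralones) and of 2-(1-arylvinyl)benzaldehydes (to 3-arylindanones); here the tether atom is the enol ether oxygen, a substrate class on which the reaction has not been shown. Ring C closes in the 6-endo-trig mode, because the exo alternative would need reductive elimination at a fully substituted, benzylic, oxygen-bearing carbon to give a benzofuranone with a quaternary centre, whereas the primary alkyl on C3 eliminates readily. The only new stereocentre, C2, is set under catalyst control: the C2-symmetric ligand differentiates the two faces of the enol ether, and hydride delivery to the Re face of C2 gives the (2S) configuration. The step needs endo over exo closure (secured by the 1,1-disubstitution at C2), hydroacylation over decarbonylation (secured by O1 chelation and the short tether, with no allylic hydrogen on the tether to allow alkene isomerisation) and chemoselectivity over the two prenyl groups (trisubstituted, and placed so that neither can reach the acyl rhodium centre in an unstrained ring).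

Step 12
Reactants: 18 (2S)-2-(2,2-dimethyl-8-prenylchroman-6-yl)-7-(methoxymethoxy)-8-prenylchroman-4-one
Product: 19 (2S)-2-(2,2-dimethyl-8-prenylchroman-6-yl)-7-hydroxy-8-prenylchroman-4-one
Conditions: 2 M HCl (aq), MeOH, 40 °C
Reagents that add atoms: none
Why: Acid-catalysed methanolysis of the aryl methoxymethyl acetal under mild conditions should free the 7-OH, and the C2 stereocentre is not touched because no base is present to open ring C to the chalcone.

**Compound list**

1 | 2,4-dihydroxybenzaldehyde | O=Cc1ccc(O)cc1O | starting material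
2 | 3-chloro-3-methylbut-1-yne | C#CC(C)(C)Cl | starting material
3 | 2-hydroxy-4-[(2-methylbut-3-yn-2-yl)oxy]benzaldehyde | O=Cc1ccc(OC(C)(C)C#C)cc1O | intermediate
4 | 2-hydroxy-4-[(2-methylbut-3-en-2-yl)oxy]benzaldehyde | O=Cc1ccc(OC(C)(C)C=C)cc1O | intermediate
5 | Claisen dienone, 2-hydroxy-4-oxo-3-prenylcyclohexa-1,5-diene-1-carbaldehyde (racemic, formed in the flask) | O=CC1=C(O)C(CC=C(C)C)C(=O)C=C1 | intermediate
6 | 2,4-dihydroxy-3-prenylbenzaldehyde | O=Cc1ccc(O)c(CC=C(C)C)c1O | intermediate
7 | 2-hydroxy-4-(methoxymethoxy)-3-prenylbenzaldehyde | O=Cc1ccc(OCOC)c(CC=C(C)C)c1O | intermediate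
8 | 4-iodophenol | Oc1ccc(I)cc1 | starting material
9 | prenyl bromide (1-bromo-3-methylbut-2-ene) | CC(C)=CCBr | starting material
10 | 4-iodo-2-prenylphenol (formed in the flask) | Oc1ccc(I)cc1CC=C(C)C | intermediate
11 | 4-iodo-2,6-diprenylphenol | Oc1c(CC=C(C)C)cc(I)cc1CC=C(C)C | intermediate
12 | 6-iodo-2,2-dimethyl-8-prenylchromane | CC(C)=CCc1cc(I)cc2c1OC(C)(C)CC2 | intermediate
13 | ethynyltrimethylsilane | C#C[Si](C)(C)C | starting material
14 | [(2,2-dimethyl-8-prenylchroman-6-yl)ethynyl]trimethylsilane | CC(C)=CCc1cc(C#C[Si](C)(C)C)cc2c1OC(C)(C)CC2 | intermediate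
15 | 6-(bromoethynyl)-2,2-dimethyl-8-prenylchromane | CC(C)=CCc1cc(C#CBr)cc2c1OC(C)(C)CC2 | intermediate
16 | 2-{[(Z)-2-bromo-1-(2,2-dimethyl-8-prenylchroman-6-yl)ethenyl]oxy}-4-(methoxymethoxy)-3-prenylbenzaldehyde | O=Cc1ccc(OCOC)c(CC=C(C)C)c1O/C(=C\Br)c1cc(CC=C(C)C)c2OC(C)(C)CCc2c1 | intermediate
17 | 2-{[1-(2,2-dimethyl-8-prenylchroman-6-yl)ethenyl]oxy}-4-(methoxymethoxy)-3-prenylbenzaldehyde | O=Cc1ccc(OCOC)c(CC=C(C)C)c1OC(=C)c1cc(CC=C(C)C)c2OC(C)(C)CCc2c1 | intermediate
18 | (2S)-2-(2,2-dimethyl-8-prenylchroman-6-yl)-7-(methoxymethoxy)-8-prenylchroman-4-one | CC(C)=CCc1cc([C@@H]2CC(=O)c3ccc(OCOC)c(CC=C(C)C)c3O2)cc2c1OC(C)(C)CC2 | intermediate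
19 | (2S)-2-(2,2-dimethyl-8-prenylchroman-6-yl)-7-hydroxy-8-prenylchroman-4-one | CC(C)=CCc1cc([C@@H]2CC(=O)c3ccc(O)c(CC=C(C)C)c3O2)cc2c1OC(C)(C)CC2 | target

**Step count and risks**

Total step count: 12. Longest linear sequence: 8 steps (steps 1–4 then 9–12; the ring B branch, steps 5–8 then 9–12, is equally long).

Steps most likely to fail:

Step 11 (carries the label "Proposed new method:"). The acyl rhodium hydride may lose carbon monoxide before insertion, the ring may close in the exo sense, or the two faces of the enol ether may be poorly distinguished. The fallback uses known chemistry and adds the aryl group last; it sets out from 7 and 12 and comes back at 18. Aldehyde 7 would be treated with HC≡CMgBr (THF, 0 °C) to give the propargylic alcohol 1-[2-hydroxy-4-(methoxymethoxy)-3-prenylphenyl]prop-2-yn-1-ol F1. MnO2 (CH2Cl2, rt) would oxidise it to the ynone 1-[2-hydroxy-4-(methoxymethoxy)-3-prenylphenyl]prop-2-yn-1-one F2. Et2NH in EtOH would then close the chromone 7-(methoxymethoxy)-8-prenyl-4H-chromen-4-one F3 by amine addition, oxa-Michael closure and loss of the amine. Iodide 12 would be converted by n-BuLi (THF, −78 °C), B(OiPr)3 and aqueous work-up into (2,2-dimethyl-8-prenylchroman-6-yl)boronic acid F4. Enantioselective conjugate addition of F4 to F3 with Pd(OCOCF3)2, the 4-tert-butyl-2-(pyridin-2-yl)-4,5-dihydrooxazole ligand in the enantiomer that gives the (2S) product, NH4PF6 and water in 1,2-dichloroethane at 60 °C would give 18. This is the established asymmetric addition of arylboronic acids to chromones.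

Step 9. The chelated, doubly ortho-substituted phenoxide may add too slowly, or may attack bromine instead of carbon so that the alkyne loses its halogen. The fallback makes the O1–C2 bond by palladium-catalysed C–O coupling of an enol triflate with the phenol, which also makes step 10 unnecessary; it sets out from 12 and 7 and comes back at 17. Iodide 12 would be lithiated (n-BuLi, THF, −78 °C) and acylated with N-methoxy-N-methylacetamide to give the methyl ketone 1-(2,2-dimethyl-8-prenylchroman-6-yl)ethan-1-one F5. KN(SiMe3)2 (THF, −78 °C) followed by PhN(SO2CF3)2 would give the enol triflate 1-(2,2-dimethyl-8-prenylchroman-6-yl)ethenyl trifluoromethanesulfonate F6. Coupling of F6 with 7 using Pd2(dba)3, 2-(di-tert-butylphosphino)biphenyl and K3PO4 in toluene at 80 °C would give 17.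

Step 12. Under acid the freed C7 hydroxyl may add to the neighbouring C8 prenyl double bond, methanol may add to a prenyl group, or the configuration at C2 may erode through reversible opening of ring C. The fallback exchanges the acetal for a silyl group under non-protic conditions and then hydrolyses at neutral pH; it sets out from 18 and comes back at 19. Treatment of 18 with Me3SiOSO2CF3 and 2,2'-bipyridyl (CH2Cl2, 0 °C) would transfer the methoxymethyl group to the pyridine nitrogen and give the aryl silyl ether (2S)-2-(2,2-dimethyl-8-prenylchroman-6-yl)-8-prenyl-7-(trimethylsilyloxy)chroman-4-one F7. Stirring F7 with water at rt would give 19.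

Further compounds
F1 | step 11 | 1-[2-hydroxy-4-(methoxymethoxy)-3-prenylphenyl]prop-2-yn-1-ol (racemic) | C#CC(O)c1ccc(OCOC)c(CC=C(C)C)c1O
F2 | step 11 | 1-[2-hydroxy-4-(methoxymethoxy)-3-prenylphenyl]prop-2-yn-1-one | C#CC(=O)c1ccc(OCOC)c(CC=C(C)C)c1O
F3 | step 11 | 7-(methoxymethoxy)-8-prenyl-4H-chromen-4-one | O=c1ccoc2c(CC=C(C)C)c(OCOC)ccc12
F4 | step 11 | (2,2-dimethyl-8-prenylchroman-6-yl)boronic acid | CC(C)=CCc1cc(B(O)O)cc2c1OC(C)(C)CC2
F5 | step 9 | 1-(2,2-dimethyl-8-prenylchroman-6-yl)ethan-1-one | CC(=O)c1cc(CC=C(C)C)c2OC(C)(C)CCc2c1
F6 | step 9 | 1-(2,2-dimethyl-8-prenylchroman-6-yl)ethenyl trifluoromethanesulfonate | C=C(OS(=O)(=O)C(F)(F)F)c1cc(CC=C(C)C)c2OC(C)(C)CCc2c1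
F7 | step 12 | (2S)-2-(2,2-dimethyl-8-prenylchroman-6-yl)-8-prenyl-7-(trimethylsilyloxy)chroman-4-one | CC(C)=CCc1cc([C@@H]2CC(=O)c3ccc(O[Si](C)(C)C)c(CC=C(C)C)c3O2)cc2c1OC(C)(C)CC2
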